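**Retrosynthetic overview**
1. Target ⇐ 16-en-15-one carrying C6 as a dimethyl acetal: exo-face Luche reduction gives the 15-alcohol, and acetal hydrolysis is the last step.
2. Ring D (C13–C16) by 5-exo vinyl-radical cyclisation; the C8–C15 bond and quaternary C8 by an intermolecular aldol of the tricyclic lactone enolate with 2-bromoacrolein.
3. Ring C by Diels–Alder reaction of butadiene with an ester-activated unsaturated spirolactone; the activating ester is then removed.
4. Key C9–C10 bond and quaternary C10 by intermolecular Michael addition of an A-ring 2-formyl ketone to diethyl methylenemalonate, then CHO reduction and lactonisation (C20–O–C7).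
5. A ring from 4,4-dimethylcyclohexenone by asymmetric nitromethane Michael addition (C5/C6), Nef reaction and Claisen formylation (C20); ring order A → lactone → C → D.

Assumption: atoms carry the ent-kaurane numbers of the target (C1 acetoxy carbon, C5–C6 CH–CHO, C7 lactone C=O, C8/C13 bridgeheads, C15 carbinol, C16=C17 methylene, C20 lactone CH2), and the cinchona-derived primary amine is defined as the pseudo-enantiomer that gives (S)-3.

**Route**

Step 1
Reactants: 1 4,4-dimethylcyclohex-2-en-1-one; 2 nitromethane
Product: 3 (S)-4,4-dimethyl-3-(nitromethyl)cyclohexan-1-one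
Conditions: 9-amino-9-deoxy-epi-quinidine or 9-amino-9-deoxy-epi-quinine (20 mol %, the pseudo-enantiomer giving the S ketone), PhCO2H (40 mol %), 2 (10 equiv), THF, 40 °C
Reagents that add atoms: none
Why: Iminium-activated organocatalytic asymmetric Michael addition in which the cinchona scaffold shields one enone face, so nitromethane adds to C5 from the other and sets the stereocentre that controls all later ones.

Step 2
Reactants: 3 (S)-4,4-dimethyl-3-(nitromethyl)cyclohexan-1-one
Product: 4 (S)-3-(dimethoxymethyl)-4,4-dimethylcyclohexan-1-one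
Conditions: NaOMe, MeOH, 0 °C; then added to conc. H2SO4/MeOH, −35 °C; aqueous work-up
Reagents that add atoms: methanol, CO
Why: Nef reaction in its acidic-methanol (Jacobson) form turns the nitronate directly into the dimethyl acetal, giving C6 at the aldehyde oxidation level in protected form without touching the non-epimerisable C5 centre.

Step 3
Reactants: 4 (S)-3-(dimethoxymethyl)-4,4-dimethylcyclohexan-1-one
Product: 5 trimethylsilyl enol ether of 4 (C1=C2)
Conditions: LDA, THF, −78 °C; TMSCl
Reagents that add atoms: chlorotrimethylsilane, C[Si](C)(C)Cl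
Why: Kinetic enolisation by LDA removes the C2 hydrogen remote from the branched C5 substituent and O-silylation traps that enolate (any minor regioisomer is removed after step 4).

Step 4
Reactants: 5 trimethylsilyl enol ether of 4
Product: 6 (S)-5-(dimethoxymethyl)-4,4-dimethylcyclohex-2-en-1-one
Conditions: Pd(OAc)2 (1.05 equiv), MeCN, rt
Reagents that add atoms: none
Why: Saegusa–Ito oxidation (Pd(II) enolate, β-hydride elimination) installs the C2=C3 double bond, which leaves C10 as the only enolisable α-carbon.

Step 5
Reactants: 6 (S)-5-(dimethoxymethyl)-4,4-dimethylcyclohex-2-en-1-one; 7 ethyl formate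
Product: 8 6-(hydroxymethylidene) enone (enol of the 2-formyl ketone)
Conditions: NaH, THF, 0 °C → rt; AcOH quench
Reagents that add atoms: none
Why: Crossed Claisen condensation with ethyl formate occurs at C10, the only α-carbon bearing hydrogens, and is driven by formation of the stable sodium enolate of the β-keto aldehyde.

Step 6
Reactants: 8 6-(hydroxymethylidene) enone; 9 diethyl methylenemalonate
Product: 10 quaternary keto aldehyde malonate
Conditions: Et3N (10 mol %), CH2Cl2, 0 °C, slow addition of 9
Reagents that add atoms: none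
Why: Intermolecular Michael addition of the enolised 2-formyl ketone to the unhindered, doubly activated acceptor forms the C9–C10 bond and quaternary C10, the acceptor approaching anti to the adjacent C5 acetal group (pseudo-axial through allylic strain) so that C9 is trans and C20 cis to C6.

Step 7
Reactants: 10 quaternary keto aldehyde malonate
Product: 11 saturated keto aldehyde malonate
Conditions: H2 (1 atm), 10% Pd/C, EtOAc, rt
Reagents that add atoms: none
Why: Catalytic hydrogenation saturates only the conjugated C2=C3 bond, removing the blocking alkene and a competing Michael acceptor while aldehyde, esters and acetal stay intact.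

Step 8
Reactants: 11 saturated keto aldehyde malonate
Product: 13 keto spirolactone ester, via hydroxy diester 12 (not isolated)
Conditions: NaBH4, EtOH/CH2Cl2, −78 → −40 °C; aq. NH4Cl; then DMAP (cat.), PhMe, 60 °C
Reagents that add atoms: none
Why: Chemoselective borohydride reduction of the aldehyde beside the hindered ketone gives the neopentyl alcohol, which closes the C20–O–C7 δ-lactone by intramolecular transesterification onto either malonate ester.

Step 9
Reactants: 13 keto spirolactone ester
Product: 14 α-phenylselanyl lactone ester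
Conditions: NaH (1.0 equiv), THF, 0 °C; PhSeCl
Reagents that add atoms: benzeneselenenyl chloride, Cl[Se]c1ccccc1
Why: Selective deprotonation of the malonate-type C8–H (far more acidic than the ketone α-hydrogens) followed by selenenylation of the enolate.

Step 10
Reactants: 14 α-phenylselanyl lactone ester
Product: 16 unsaturated spirolactone ester, via selenoxide 15 (not isolated)
Conditions: 30% H2O2, pyridine, CH2Cl2, 0 °C → rt
Reagents that add atoms: none
Why: Oxidation to the selenoxide and spontaneous syn-elimination toward C9 (the only β-hydrogens) gives the ester-activated α,β-unsaturated lactone.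

Step 11
Reactants: 16 unsaturated spirolactone ester; 17 buta-1,3-diene
Product: 18 Diels–Alder adduct (ring C)
Conditions: 17 (excess), ZnCl2 (1 equiv), CH2Cl2, sealed tube, rt
Reagents that add atoms: none
Why: Lewis-acid-promoted Diels–Alder reaction of the doubly activated dienophile builds ring C cis-fused (suprafacial), the diene adding to the lactone face flanked by the flat C1 ketone and away from the bulky C5 acetal side, which sets C9.

Step 12
Reactants: 18 Diels–Alder adduct
Product: 19 tricyclic keto lactone (C8–H)
Conditions: LiCl, H2O, DMSO, 150 °C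
Reagents that add atoms: none
Why: Krapcho dealkoxycarbonylation (chloride SN2 at the ethyl group, then decarboxylation) removes the activating ester, while the neopentyl lactone CH2–O carbon is not attacked.

Step 13
Reactants: 19 tricyclic keto lactone
Product: 20 C1 alcohol
Conditions: NaBH4, MeOH, −20 °C
Reagents that add atoms: none
Why: Borohydride attacks the C1 ketone along the axial trajectory, anti to the axial C20 substituent on the neighbouring quaternary carbon, giving the equatorial 1-alcohol cis to C20.

Step 14
Reactants: 20 C1 alcohol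
Product: 21 C1 triethylsilyl ether
Conditions: TESCl, imidazole, DMAP (cat.), DMF, 40 °C
Reagents that add atoms: chlorotriethylsilane, CC[Si](CC)(CC)Cl
Why: Imidazole-mediated silylation (no silyl triflate, which would attack the acetal) masks the alcohol against the strong base of step 16 and prevents transfer of the lactone acyl group to O1.

Step 15
Reactants: 22 acrolein
Product: 24 2-bromoacrolein, via 2,3-dibromopropanal 23 (not isolated)
Conditions: Br2, CH2Cl2, −78 °C; then Et3N, 0 °C; used at once as a solution
Reagents that add atoms: bromine, BrBr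
Why: Bromine addition to the alkene followed by E1cB dehydrobromination gives the α-bromo enal.

Step 16
Reactants: 21 C1 triethylsilyl ether; 24 2-bromoacrolein
Product: 25 aldol adduct (C15 epimers)
Conditions: LDA (1.05 equiv), THF, −78 °C; then 24, −78 °C; AcOH quench at −78 °C
Reagents that add atoms: none
Why: Intermolecular aldol addition of the lithium lactone enolate to the aldehyde (1,2-addition) forms the C8–C15 bond and quaternary C8, the electrophile entering anti to C11 and syn to H9 as usual for a ring-fusion enolate (cis-fused outcome) and away from the C1 silyl ether; C15 is left open because steps 18 and 21 reset it.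

Step 17
Reactants: 25 aldol adduct
Product: 26 tetracyclic allylic alcohol (C15 epimers)
Conditions: Bu3SnH, AIBN (cat.), PhH (0.02 M), 80 °C
Reagents that add atoms: none
Why: Tin-mediated 5-exo-trig cyclisation of the C16 vinyl radical onto C13 of the ring-C alkene closes ring D as the bicyclo[3.2.1]octane with the exocyclic methylene, the C13 configuration being dictated by the bridge.

Step 18
Reactants: 26 tetracyclic allylic alcohol
Product: 27 16-en-15-one silyl ether
Conditions: Dess–Martin periodinane, NaHCO3, CH2Cl2, rt
Reagents that add atoms: none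
Why: Dess–Martin oxidation converges both C15 epimers into the α-methylene ketone.

Step 19
Reactants: 27 16-en-15-one silyl ether
Product: 28 1-hydroxy enone
Conditions: TBAF, AcOH (1:1), THF, rt
Reagents that add atoms: none
Why: Buffered fluoride desilylation cleaves the Si–O bond without opening the lactone or touching the acetal.

Step 20
Reactants: 28 1-hydroxy enone
Product: 29 1-acetoxy enone
Conditions: Ac2O, pyridine, DMAP (cat.), CH2Cl2, rt
Reagents that add atoms: acetic anhydride, CC(=O)OC(C)=O
Why: DMAP-catalysed acylation of the equatorial secondary alcohol installs the 1-acetate with no stereocentre affected.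

Step 21
Reactants: 29 1-acetoxy enone
Product: 30 15-hydroxy dimethyl acetal
Conditions: NaBH4, CeCl3·7H2O, MeOH, −78 °C
Reagents that add atoms: none
Why: Luche 1,2-reduction delivers hydride to C15 from the exo face of the bicyclo[3.2.1]octane (away from the three-carbon bridge), giving the endo 15-alcohol of the target without conjugate reduction or loss of the acetate.

Step 22
Reactants: 30 15-hydroxy dimethyl acetal
Product: 31 CNP0117386.1 (target)
Conditions: TsOH·H2O (cat.), acetone/H2O (10:1), rt
Reagents that add atoms: water, O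
Why: Mild acid-catalysed acetal hydrolysis unmasks the C6 aldehyde last, under conditions that leave acetate, lactone and allylic alcohol intact and do not enolise C5.

**Compound list**
1 | 4,4-dimethylcyclohex-2-en-1-one | O=C1C=CC(C)(C)CC1 | starting material
2 | nitromethane | C[N+](=O)[O-] | starting material
3 | (S)-4,4-dimethyl-3-(nitromethyl)cyclohexan-1-one | O=C1CCC(C)(C)[C@@H](C[N+](=O)[O-])C1 | intermediate
4 | (S)-3-(dimethoxymethyl)-4,4-dimethylcyclohexan-1-one | O=C1CCC(C)(C)[C@@H](C(OC)OC)C1 | intermediate
5 | {[(5S)-5-(dimethoxymethyl)-4,4-dimethylcyclohex-1-en-1-yl]oxy}trimethylsilane | C[Si](C)(C)OC1=CCC(C)(C)[C@@H](C(OC)OC)C1 | intermediate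
6 | (S)-5-(dimethoxymethyl)-4,4-dimethylcyclohex-2-en-1-one | O=C1C=CC(C)(C)[C@@H](C(OC)OC)C1 | intermediate
7 | ethyl formate | CCOC=O | starting material
8 | 5-(dimethoxymethyl)-6-(hydroxymethylidene)-4,4-dimethylcyclohex-2-en-1-one (Z-enol of the 6-formyl enone; C5 as in 6) | O=C1C=CC(C)(C)[C@@H](C(OC)OC)/C1=C/O | intermediate
9 | diethyl methylenemalonate (diethyl 2-methylidenepropanedioate; stabilised, distilled before use) | C=C(C(=O)OCC)C(=O)OCC | starting material
10 | diethyl 2-{[6-(dimethoxymethyl)-1-formyl-5,5-dimethyl-2-oxocyclohex-3-en-1-yl]methyl}propanedioate; malonylmethyl arm (C9) trans and CHO (C20) cis to the acetal group | O=C[C@]1(CC(C(=O)OCC)C(=O)OCC)[C@H](C(OC)OC)C(C)(C)C=CC1=O | intermediate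
11 | diethyl 2-{[2-(dimethoxymethyl)-1-formyl-3,3-dimethyl-6-oxocyclohexyl]methyl}propanedioate; same relative configuration as 10 | O=C[C@]1(CC(C(=O)OCC)C(=O)OCC)[C@H](C(OC)OC)C(C)(C)CCC1=O | intermediate
12 | diethyl 2-{[2-(dimethoxymethyl)-1-(hydroxymethyl)-3,3-dimethyl-6-oxocyclohexyl]methyl}propanedioate (hydroxy diester) | OC[C@]1(CC(C(=O)OCC)C(=O)OCC)[C@H](C(OC)OC)C(C)(C)CCC1=O | intermediate
13 | ethyl 7-(dimethoxymethyl)-8,8-dimethyl-3,11-dioxo-2-oxaspiro[5.5]undecane-4-carboxylate; lactone CH2O cis to the acetal group; mixture of epimers at the ester-bearing carbon (C8) | CCOC(=O)C1C[C@@]2(COC1=O)[C@H](C(OC)OC)C(C)(C)CCC2=O | intermediate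
14 | 4-(phenylselanyl) derivative of 13 (selenium on C8) | CCOC(=O)C1([Se]c3ccccc3)C[C@@]2(COC1=O)[C@H](C(OC)OC)C(C)(C)CCC2=O | intermediate
15 | selenoxide of 14 | CCOC(=O)C1([Se](=O)c3ccccc3)C[C@@]2(COC1=O)[C@H](C(OC)OC)C(C)(C)CCC2=O | intermediate
16 | ethyl 7-(dimethoxymethyl)-8,8-dimethyl-3,11-dioxo-2-oxaspiro[5.5]undec-4-ene-4-carboxylate (C8=C9) | CCOC(=O)C1=C[C@@]2(COC1=O)[C@H](C(OC)OC)C(C)(C)CCC2=O | intermediate
17 | buta-1,3-diene | C=CC=C | starting material
18 | tricyclic adduct: cyclohexene ring C (C12=C13) cis-fused at C8–C9 to the spirolactone on the face syn to the C1 ketone; CO2Et on C8 syn to H9; C1 ketone; C6 dimethyl acetal | CCOC(=O)[C@]12CC=CC[C@H]1[C@@]3(COC2=O)[C@H](C(OC)OC)C(C)(C)CCC3=O | intermediate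
19 | de-ethoxycarbonylated tricyclic keto lactone (C8–H, epimer mixture) | C12CC=CC[C@H]1[C@@]3(COC2=O)[C@H](C(OC)OC)C(C)(C)CCC3=O | intermediate
20 | C1 alcohol of 19 (equatorial OH, cis to C20 and to the acetal group) | C12CC=CC[C@H]1[C@@]3(COC2=O)[C@H](C(OC)OC)C(C)(C)CC[C@@H]3O | intermediate
21 | triethylsilyl ether of 20 | C12CC=CC[C@H]1[C@@]3(COC2=O)[C@H](C(OC)OC)C(C)(C)CC[C@@H]3O[Si](CC)(CC)CC | intermediate
22 | acrolein (prop-2-enal) | C=CC=O | starting material
23 | 2,3-dibromopropanal | O=CC(Br)CBr | intermediate
24 | 2-bromoacrolein (2-bromoprop-2-enal) | C=C(Br)C=O | intermediate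
25 | aldol adduct: C8 bears CH(OH)C(Br)=CH2 syn to H9 (C15 epimers) | C=C(Br)C(O)[C@]12CC=CC[C@H]1[C@@]3(COC2=O)[C@H](C(OC)OC)C(C)(C)CC[C@@H]3O[Si](CC)(CC)CC | intermediate
26 | 15-hydroxy-16-ene tetracycle (bicyclo[3.2.1]octane C/D, C15 epimers); 1-OTES; C6 dimethyl acetal | C=C1[C@@H]2CC[C@@H]3[C@](C2)(C(=O)OC[C@]32[C@@H](O[Si](CC)(CC)CC)CCC(C)(C)[C@H]2C(OC)OC)C1O | intermediate
27 | 16-en-15-one; 1-OTES; C6 dimethyl acetal | C=C1[C@@H]2CC[C@@H]3[C@](C2)(C(=O)OC[C@]32[C@@H](O[Si](CC)(CC)CC)CCC(C)(C)[C@H]2C(OC)OC)C1=O | intermediate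
28 | 1-hydroxy-16-en-15-one; C6 dimethyl acetal | C=C1[C@@H]2CC[C@@H]3[C@](C2)(C(=O)OC[C@]32[C@@H](O)CCC(C)(C)[C@H]2C(OC)OC)C1=O | intermediate
29 | 1-acetoxy-16-en-15-one; C6 dimethyl acetal | C=C1[C@@H]2CC[C@@H]3[C@](C2)(C(=O)OC[C@]32[C@@H](OC(C)=O)CCC(C)(C)[C@H]2C(OC)OC)C1=O | intermediate
30 | dimethyl acetal of the target (1-acetate, endo 15-alcohol) | C=C1[C@@H]2CC[C@@H]3[C@](C2)(C(=O)OC[C@]32[C@@H](OC(C)=O)CCC(C)(C)[C@H]2C(OC)OC)[C@@H]1O | intermediate
31 | CNP0117386.1 | C=C1[C@@H]2CC[C@@H]3[C@](C2)(C(=O)OC[C@]32[C@@H](OC(C)=O)CCC(C)(C)[C@H]2C=O)[C@@H]1O | target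

**Totals and risks**

Total step count: 22. Longest linear sequence: 21 (steps 1–14 and 16–22; step 15 is a one-step branch).

The three steps most likely to fail are steps 1, 11 and 16.

Step 1 may be slow or poorly selective because the enone β-carbon sits next to a quaternary centre. The fallback sets out from 1: Rh(I)/(R)-BINAP-catalysed 1,4-addition of potassium vinyltrifluoroborate (dioxane/H2O, Et3N, 80 °C) gives (R)-4,4-dimethyl-3-vinylcyclohexan-1-one F1. Ozonolysis (O3, CH2Cl2, −78 °C; Me2S) gives (S)-2,2-dimethyl-5-oxocyclohexane-1-carbaldehyde F2. Aldehyde-selective acetalisation (HC(OMe)3, CeCl3·7H2O, MeOH) then comes back to the route at 4.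

Step 11 may fail because the dienophile β-carbon is neopentyl and the Lewis acid can attack the acetal. The fallback sets out from 16: thermal cycloaddition with the far more nucleophilic 2-(trimethylsilyloxy)buta-1,3-diene (PhMe, 80 °C; the silyloxy group directs C11 to C9) gives the C12 silyl enol ether adduct F3. CsF/PhNTf2 (DME) converts it into the C12 enol triflate F4. Pd(OAc)2/PPh3 with HCO2H/Bu3N (DMF, 60 °C) reduces the triflate to the C12=C13 alkene, coming back to the route at 18.

Step 16 builds a quaternary centre in a crowded, reversible aldol and may give low conversion or retro-aldol. The fallback sets out from 21: irreversible C-alkylation of the same enolate with 2,3-dibromopropene (LDA, THF/DMPU, −78 → −20 °C) gives the 8-(2-bromoallyl) lactone F5. Bu3SnH/AIBN cyclisation gives the 15-deoxy 16-ene tetracycle F6. Allylic hydroxylation at C15 (SeO2 cat., t-BuOOH, CH2Cl2) then comes back to the route at 26; either C15 epimer serves because step 18 follows.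

**Further compounds**
F1 | step 1 | (R)-4,4-dimethyl-3-vinylcyclohexan-1-one | O=C1CCC(C)(C)[C@@H](C=C)C1
F2 | step 1 | (S)-2,2-dimethyl-5-oxocyclohexane-1-carbaldehyde | O=C1CCC(C)(C)[C@@H](C=O)C1
F3 | step 11 | C12 trimethylsilyl enol ether analogue of 18 (C12(OTMS)=C13) | CCOC(=O)[C@]12CC=C(O[Si](C)(C)C)C[C@H]1[C@@]3(COC2=O)[C@H](C(OC)OC)C(C)(C)CCC3=O
F4 | step 11 | C12 enol triflate analogue of 18 (C12(OTf)=C13) | CCOC(=O)[C@]12CC=C(OS(=O)(=O)C(F)(F)F)C[C@H]1[C@@]3(COC2=O)[C@H](C(OC)OC)C(C)(C)CCC3=O
F5 | step 16 | 8-(2-bromoallyl) derivative of 21 (allyl group syn to H9) | C=C(Br)C[C@]12CC=CC[C@H]1[C@@]3(COC2=O)[C@H](C(OC)OC)C(C)(C)CC[C@@H]3O[Si](CC)(CC)CC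
F6 | step 16 | 15-deoxy analogue of 26 (C15 is CH2) | C=C1[C@@H]2CC[C@@H]3[C@](C2)(C(=O)OC[C@]32[C@@H](O[Si](CC)(CC)CC)CCC(C)(C)[C@H]2C(OC)OC)C1
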